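**Retrosynthetic overview**

1. Kushenol B ⇐ its 2',4'-diacetate 33 ⇐ 7-O-(1,1-dimethylallyl) ether 31 (aromatic Claisen rearrangement to C6) ⇐ 8-lavandulyl flavanone 29 ⇐ C8 iodide 17 + (S)-lavandulylzinc iodide 27 (Negishi coupling, C8–CH2 bond).
2. The route rests on one feature: the carbonyl carbon C4 is bonded to C4a of a phloroglucinol-type A ring in which, while C6 and C8 are still unsubstituted, the two ring carbons ortho to O1 (the future C4a and C8) are homotopic. The pyranone (C) ring can therefore be closed at C4–C4a, a bond remote from C2, by intramolecular Friedel–Crafts acylation of an open-chain 3-aryl-3-aryloxypropanoic acid, with no regiochemical question.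
3. C2 is set before ring closure: catalytic asymmetric acetate aldol on 2,4-diacetoxybenzaldehyde gives the (R)-carbinol, and Mitsunobu inversion with 3,5-bis(benzyloxy)phenol forms O1–C2 as S.
4. The lavandulyl stereocentre comes from a deconjugative Evans α-prenylation of the N-(3-methylbut-2-enoyl)oxazolidinone.
5. Ring order: A and B rings are bought; the C ring is the only ring formed (step 6); the side chains enter afterwards, C8 (iodination, coupling) before C6 (Claisen).

Key step: step 6

**Remarks and assumptions**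

- The B-ring phenols are carried as acetates. They must be electron-withdrawing through steps 4–6 and must come off at the end without base, because base would open the flavanone (chalcone or quinone methide) and erase C2.
- The antipode of the aldol catalyst is chosen so that the nucleophile adds to the Re face of the aldehyde; the sense is to be confirmed on 7 (Mosher esters) before material is committed.
- Covalent intermediates that are made and consumed in one flask are numbered; salts or ate-complexes that are only protonated on work-up, and catalyst-bound species, are not.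
- The lavandulyl stereocentre is called S in 24–27 and R once its CH2 carries the aryl ring; this is a change of CIP priority, not of configuration.
- LDA is used as a commercial solution.

**Route**

Step 1
Reactants: 1 2,4-dihydroxybenzaldehyde
Product: 2 2,4-diacetoxybenzaldehyde
Conditions: Ac2O, Et3N, DMAP (cat.), CH2Cl2, 0 °C to rt
Reagents that add atoms: acetic anhydride CC(=O)OC(C)=O
Why: DMAP-catalysed O-acetylation of both phenols gives the diacetate, which keeps the B ring electron-poor for the later benzylic substitution and acylation steps and can be removed at the end without base.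

Step 2
Reactants: 3 tert-butyl acetate
Product: 5 1-tert-butoxy-1-(tert-butyldimethylsilyloxy)ethene, via tert-butyl acetate lithium enolate 4 (not isolated)
Conditions: LDA, THF, −78 °C; then TBSCl, DMPU, −78 °C to rt
Reagents that add atoms: tert-butyldimethylsilyl chloride CC(C)(C)[Si](C)(C)Cl
Why: Kinetic ester enolate formation followed by O-silylation in a dipolar cosolvent is the standard preparation of acetate-derived silyl ketene acetals.

Step 3
Reactants: 2 2,4-diacetoxybenzaldehyde; 5 1-tert-butoxy-1-(tert-butyldimethylsilyloxy)ethene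
Product: 7 tert-butyl (3R)-3-(2,4-diacetoxyphenyl)-3-hydroxypropanoate, via trichlorosilyl aldolate 6 (not isolated)
Conditions: SiCl4, chiral binaphthyldiamine-derived bisphosphoramide (5 mol%), iPr2NEt (10 mol%), CH2Cl2, −78 °C; then sat. aq. NaHCO3
Reagents that add atoms: none
Why: Mukaiyama acetate aldol under Lewis-base activation of SiCl4: the chiral phosphoramide-bound trichlorosilyl cation binds the aldehyde and shields one face, so the ketene acetal adds to the Re face through an open transition state and sets C2 as the (R)-carbinol, while the aryl acetates are inert to the Lewis acid at −78 °C.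

Step 4
Reactants: 7 tert-butyl (3R)-3-(2,4-diacetoxyphenyl)-3-hydroxypropanoate; 8 3,5-bis(benzyloxy)phenol
Product: 9 tert-butyl (3S)-3-[3,5-bis(benzyloxy)phenoxy]-3-(2,4-diacetoxyphenyl)propanoate
Conditions: PPh3, DIAD, toluene, 0 °C to rt
Reagents that add atoms: none
Why: Mitsunobu etherification: the phenol (pKa about 9) displaces the alkoxyphosphonium group by SN2 with inversion, turning the (R)-carbinol into the (S)-aryl ether, and the two acetoxy groups together with the β-ester disfavour a benzylic cation that would erode the configuration.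

Step 5
Reactants: 9 tert-butyl (3S)-3-[3,5-bis(benzyloxy)phenoxy]-3-(2,4-diacetoxyphenyl)propanoate
Product: 11 (3S)-3-[3,5-bis(benzyloxy)phenoxy]-3-(2,4-diacetoxyphenyl)propanoic acid, via trimethylsilyl ester 10 (not isolated)
Conditions: TMSOTf, 2,6-lutidine, CH2Cl2, 0 °C; then aq. citric acid
Reagents that add atoms: none
Why: Silyl triflate-induced tert-butyl ester cleavage (loss of isobutene, silyl ester hydrolysed on work-up) frees the acid without protic strong acid, so the electron-rich triether ring is neither tert-butylated nor debenzylated, and no base touches the β-aryloxy ester.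

Step 6
Reactants: 11 (3S)-3-[3,5-bis(benzyloxy)phenoxy]-3-(2,4-diacetoxyphenyl)propanoic acid
Product: 13 (2S)-5,7-bis(benzyloxy)-2-(2,4-diacetoxyphenyl)chroman-4-one, via mixed trifluoroacetic anhydride 12 (not isolated)
Conditions: TFAA (1.3 equiv), CH2Cl2 (0.05 M), 0 °C to rt
Reagents that add atoms: none
Why: TFAA converts the acid into the mixed anhydride 12, an acylium equivalent that is attacked by the ring carbon ortho to the aryloxy oxygen, and loss of the ring proton gives the aryl ketone, forming C4–C4a and closing the pyranone ring. This is the intramolecular Friedel–Crafts acylation of 3-aryloxypropanoic acids used for chroman-4-ones, here on a 1,3,5-trioxygenated ring that is nucleophilic enough to need no metal Lewis acid. The ring closes by 6-exo-trig attack of the arene carbon on the acyl carbon. No stereocentre is made, and C2 is carried through because no bond to it is formed or broken. The two carbons ortho to O1 are homotopic, so there is no regiochemical choice; the para carbon cannot reach the tether, and intermolecular acylation is held back by dilution and by the small excess of TFAA. The selectivity that matters is retention at C2: acid-induced heterolysis of the benzylic C2–O1 bond is suppressed by the two acetoxy groups, which deny the cation the donor stabilisation that a free or alkylated resorcinol ring would give.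

Step 7
Reactants: 13 (2S)-5,7-bis(benzyloxy)-2-(2,4-diacetoxyphenyl)chroman-4-one
Product: 14 (2S)-5,7-bis(benzyloxy)-2-(2,4-diacetoxyphenyl)-8-iodochroman-4-one
Conditions: NIS, TFA (cat.), MeCN, 0 °C to rt, dark
Reagents that add atoms: N-iodosuccinimide O=C1CCC(=O)N1I
Why: Electrophilic aromatic iodination: with both A-ring oxygens alkylated, C6 is buttressed between two benzyloxy groups and iodine is taken up at C8 next to O1 (the pattern of 5,7-di-O-alkyl flavonoids), whereas a free chelated 5-OH would direct to C6, which is why iodination precedes debenzylation; the acetylated B ring is too deactivated to react.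

Step 8
Reactants: 14 (2S)-5,7-bis(benzyloxy)-2-(2,4-diacetoxyphenyl)-8-iodochroman-4-one
Product: 16 (2S)-2-(2,4-diacetoxyphenyl)-5,7-dihydroxy-8-iodochroman-4-one, via bis(dichloroboryl) ether 15 (not isolated)
Conditions: BCl3, C6HMe5, CH2Cl2, −78 °C; then aq. NaHCO3
Reagents that add atoms: none
Why: Lewis-acid debenzylation of aryl benzyl ethers with pentamethylbenzene as a non-basic benzyl cation trap runs at −78 °C and should leave the aryl iodide (which hydrogenolysis would remove), the aryl acetates and C2 untouched.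

Step 9
Reactants: 16 (2S)-2-(2,4-diacetoxyphenyl)-5,7-dihydroxy-8-iodochroman-4-one
Product: 17 (2S)-7-(tert-butyldimethylsilyloxy)-2-(2,4-diacetoxyphenyl)-5-hydroxy-8-iodochroman-4-one
Conditions: TBSCl, imidazole, DMF, 0 °C
Reagents that add atoms: tert-butyldimethylsilyl chloride CC(C)(C)[Si](C)(C)Cl
Why: Silylation of the more acidic, non-chelated 7-OH (the 5-OH is locked in a hydrogen bond to C4=O) removes the acidic proton next to the C–I bond before the organozinc coupling.

Step 10
Reactants: 18 3-methylbut-2-enoic acid; 19 (4S)-4-benzyloxazolidin-2-one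
Product: 21 (4S)-4-benzyl-3-(3-methylbut-2-enoyl)oxazolidin-2-one, via mixed pivalic anhydride 20 (not isolated)
Conditions: PivCl, Et3N, THF, −20 °C; then LiCl, 19, −20 °C to rt
Reagents that add atoms: none
Why: N-Acylation of the oxazolidinone through the mixed pivalic anhydride (LiCl/Et3N) occurs at the less hindered carbonyl of the anhydride.

Step 11
Reactants: 21 (4S)-4-benzyl-3-(3-methylbut-2-enoyl)oxazolidin-2-one; 22 1-bromo-3-methylbut-2-ene
Product: 24 (4S)-4-benzyl-3-[(2S)-5-methyl-2-(prop-1-en-2-yl)hex-4-enoyl]oxazolidin-2-one, via sodium dienolate 23 (not isolated)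
Conditions: NaHMDS, THF, −78 °C; then 22, −78 to −40 °C
Reagents that add atoms: none
Why: Evans alkylation in its deconjugative form: γ-deprotonation gives the chelated Z-dienolate, which is alkylated at the α-carbon on the face opposite the benzyl group, setting the lavandulyl stereocentre and leaving the isopropenyl group.

Step 12
Reactants: 24 (4S)-4-benzyl-3-[(2S)-5-methyl-2-(prop-1-en-2-yl)hex-4-enoyl]oxazolidin-2-one
Product: 25 (2S)-5-methyl-2-(prop-1-en-2-yl)hex-4-en-1-ol ((S)-lavandulol)
Conditions: LiBH4, MeOH (1 equiv), Et2O, 0 °C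
Reagents that add atoms: none
Why: Borohydride reduction of the exocyclic imide carbonyl releases the primary alcohol and the intact auxiliary under conditions too mild to epimerise or conjugate the α-vinyl stereocentre.

Step 13
Reactants: 25 (2S)-5-methyl-2-(prop-1-en-2-yl)hex-4-en-1-ol
Product: 26 (3S)-3-(iodomethyl)-2,6-dimethylhepta-1,5-diene ((S)-lavandulyl iodide)
Conditions: PPh3, I2, imidazole, CH2Cl2, 0 °C to rt
Reagents that add atoms: iodine II
Why: Appel-type iodination replaces the primary hydroxyl by SN2 at CH2, so the adjacent stereocentre is not involved.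

Step 14
Reactants: 17 (2S)-7-(tert-butyldimethylsilyloxy)-2-(2,4-diacetoxyphenyl)-5-hydroxy-8-iodochroman-4-one; 26 (3S)-3-(iodomethyl)-2,6-dimethylhepta-1,5-diene
Product: 28 (2S)-7-(tert-butyldimethylsilyloxy)-2-(2,4-diacetoxyphenyl)-5-hydroxy-8-[(2R)-5-methyl-2-(prop-1-en-2-yl)hex-4-en-1-yl]chroman-4-one, via (S)-lavandulylzinc iodide 27 (not isolated)
Conditions: 26, Zn dust (TMSCl-activated), LiCl, THF, 40 °C; then 17, Pd(OAc)2 (5 mol%), SPhos (10 mol%), THF/NMP, rt to 45 °C
Reagents that add atoms: none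
Why: Negishi sp3–sp2 coupling: LiCl-assisted zinc insertion gives the primary alkylzinc iodide (its stereocentre is β to zinc and not involved), and the bulky biarylphosphine should make reductive elimination at the hindered C8 faster than β-hydride elimination, while ketone, aryl acetates and silyl ether are inert to RZnI and the chelated 5-OH is protonated only slowly (an excess of 27 covers this).

Step 15
Reactants: 28 (2S)-7-(tert-butyldimethylsilyloxy)-2-(2,4-diacetoxyphenyl)-5-hydroxy-8-[(2R)-5-methyl-2-(prop-1-en-2-yl)hex-4-en-1-yl]chroman-4-one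
Product: 29 (2S)-2-(2,4-diacetoxyphenyl)-5,7-dihydroxy-8-[(2R)-5-methyl-2-(prop-1-en-2-yl)hex-4-en-1-yl]chroman-4-one
Conditions: TBAF, AcOH (1:1), THF, 0 °C
Reagents that add atoms: none
Why: Fluoride cleavage of the aryl silyl ether, buffered with acetic acid so that no free phenoxide or basic fluoride can open the flavanone or shift acetyl groups.

Step 16
Reactants: 29 (2S)-2-(2,4-diacetoxyphenyl)-5,7-dihydroxy-8-[(2R)-5-methyl-2-(prop-1-en-2-yl)hex-4-en-1-yl]chroman-4-one; 30 tert-butyl 2-methylbut-3-en-2-yl carbonate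
Product: 31 (2S)-2-(2,4-diacetoxyphenyl)-5-hydroxy-7-[(2-methylbut-3-en-2-yl)oxy]-8-[(2R)-5-methyl-2-(prop-1-en-2-yl)hex-4-en-1-yl]chroman-4-one
Conditions: Pd(PPh3)4 (5 mol%), THF, 0 °C
Reagents that add atoms: none
Why: Palladium-catalysed decarboxylative O-allylation (Tsuji–Trost) with a tertiary allylic carbonate gives the branched 1,1-dimethylallyl aryl ether under kinetic control at low temperature, and only the acidic 7-OH reacts because the 5-OH is chelated and the B ring is acetylated.

Step 17
Reactants: 31 (2S)-2-(2,4-diacetoxyphenyl)-5-hydroxy-7-[(2-methylbut-3-en-2-yl)oxy]-8-[(2R)-5-methyl-2-(prop-1-en-2-yl)hex-4-en-1-yl]chroman-4-one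
Product: 33 (2S)-2-(2,4-diacetoxyphenyl)-5,7-dihydroxy-6-(3-methylbut-2-en-1-yl)-8-[(2R)-5-methyl-2-(prop-1-en-2-yl)hex-4-en-1-yl]chroman-4-one, via C6 dienone 32 (not isolated)
Conditions: Eu(fod)3 (10 mol%), CHCl3, 60 °C
Reagents that add atoms: none
Why: Aromatic Claisen rearrangement: with C8 occupied, the [3,3] shift can deliver the allyl terminus only to C6, where the dienone re-aromatises, so the 1,1-dimethylallyl ether becomes the C6 prenyl group.

Step 18
Reactants: 33 (2S)-2-(2,4-diacetoxyphenyl)-5,7-dihydroxy-6-(3-methylbut-2-en-1-yl)-8-[(2R)-5-methyl-2-(prop-1-en-2-yl)hex-4-en-1-yl]chroman-4-one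
Product: 34 Kushenol B
Conditions: NH4OAc, MeOH/H2O (4:1), rt
Reagents that add atoms: none
Why: Ammonium acetate-mediated solvolysis of aryl acetates at neutral pH removes both acetyl groups without the base that would racemise C2 and without the acid that would cyclise the prenyl and lavandulyl groups onto the neighbouring phenols.

**Compound list**

1 | 2,4-dihydroxybenzaldehyde | O=Cc1ccc(O)cc1O | starting material
2 | 2,4-diacetoxybenzaldehyde (4-formyl-1,3-phenylene diacetate) | O=Cc1ccc(OC(C)=O)cc1OC(C)=O | intermediate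
3 | tert-butyl acetate | CC(=O)OC(C)(C)C | starting material
4 | lithium 1-tert-butoxyethen-1-olate (lithium enolate of 3) | C=C([O-])OC(C)(C)C.[Li+] | intermediate (not isolated)
5 | 1-tert-butoxy-1-(tert-butyldimethylsilyloxy)ethene | C=C(OC(C)(C)C)O[Si](C)(C)C(C)(C)C | intermediate
6 | tert-butyl (3R)-3-(2,4-diacetoxyphenyl)-3-(trichlorosilyloxy)propanoate | Cl[Si](Cl)(Cl)O[C@@H](c1ccc(OC(C)=O)cc1OC(C)=O)CC(=O)OC(C)(C)C | intermediate (not isolated)
7 | tert-butyl (3R)-3-(2,4-diacetoxyphenyl)-3-hydroxypropanoate | O[C@@H](c1ccc(OC(C)=O)cc1OC(C)=O)CC(=O)OC(C)(C)C | intermediate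
8 | 3,5-bis(benzyloxy)phenol | Oc1cc(OCc2ccccc2)cc(OCc2ccccc2)c1 | starting material
9 | tert-butyl (3S)-3-[3,5-bis(benzyloxy)phenoxy]-3-(2,4-diacetoxyphenyl)propanoate | c1c(OCc2ccccc2)cc(OCc2ccccc2)cc1O[C@H](c1ccc(OC(C)=O)cc1OC(C)=O)CC(=O)OC(C)(C)C | intermediate
10 | trimethylsilyl (3S)-3-[3,5-bis(benzyloxy)phenoxy]-3-(2,4-diacetoxyphenyl)propanoate | c1c(OCc2ccccc2)cc(OCc2ccccc2)cc1O[C@H](c1ccc(OC(C)=O)cc1OC(C)=O)CC(=O)O[Si](C)(C)C | intermediate (not isolated)
11 | (3S)-3-[3,5-bis(benzyloxy)phenoxy]-3-(2,4-diacetoxyphenyl)propanoic acid | c1c(OCc2ccccc2)cc(OCc2ccccc2)cc1O[C@H](c1ccc(OC(C)=O)cc1OC(C)=O)CC(=O)O | intermediate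
12 | (3S)-3-[3,5-bis(benzyloxy)phenoxy]-3-(2,4-diacetoxyphenyl)propanoic trifluoroacetic anhydride | c1c(OCc2ccccc2)cc(OCc2ccccc2)cc1O[C@H](c1ccc(OC(C)=O)cc1OC(C)=O)CC(=O)OC(=O)C(F)(F)F | intermediate (not isolated)
13 | (2S)-5,7-bis(benzyloxy)-2-(2,4-diacetoxyphenyl)chroman-4-one | c1c(OCc2ccccc2)cc(OCc2ccccc2)c2c1O[C@H](c1ccc(OC(C)=O)cc1OC(C)=O)CC2=O | intermediate
14 | (2S)-5,7-bis(benzyloxy)-2-(2,4-diacetoxyphenyl)-8-iodochroman-4-one | Ic1c(OCc2ccccc2)cc(OCc2ccccc2)c2c1O[C@H](c1ccc(OC(C)=O)cc1OC(C)=O)CC2=O | intermediate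
15 | (2S)-2-(2,4-diacetoxyphenyl)-5,7-bis(dichloroboryloxy)-8-iodochroman-4-one | Ic1c(OB(Cl)Cl)cc(OB(Cl)Cl)c2c1O[C@H](c1ccc(OC(C)=O)cc1OC(C)=O)CC2=O | intermediate (not isolated)
16 | (2S)-2-(2,4-diacetoxyphenyl)-5,7-dihydroxy-8-iodochroman-4-one | Ic1c(O)cc(O)c2c1O[C@H](c1ccc(OC(C)=O)cc1OC(C)=O)CC2=O | intermediate
17 | (2S)-7-(tert-butyldimethylsilyloxy)-2-(2,4-diacetoxyphenyl)-5-hydroxy-8-iodochroman-4-one | Ic1c(O[Si](C)(C)C(C)(C)C)cc(O)c2c1O[C@H](c1ccc(OC(C)=O)cc1OC(C)=O)CC2=O | intermediate
18 | 3-methylbut-2-enoic acid | CC(C)=CC(=O)O | starting material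
19 | (4S)-4-benzyloxazolidin-2-one | O=C1N[C@@H](Cc2ccccc2)CO1 | starting material
20 | 3-methylbut-2-enoic pivalic anhydride | CC(C)=CC(=O)OC(=O)C(C)(C)C | intermediate (not isolated)
21 | (4S)-4-benzyl-3-(3-methylbut-2-enoyl)oxazolidin-2-one | CC(C)=CC(=O)N1[C@@H](Cc2ccccc2)COC1=O | intermediate
22 | 1-bromo-3-methylbut-2-ene (prenyl bromide) | CC(C)=CCBr | starting material
23 | sodium (Z)-dienolate of 21 | C=C(C)/C=C(\[O-])N1[C@@H](Cc2ccccc2)COC1=O.[Na+] | intermediate (not isolated)
24 | (4S)-4-benzyl-3-[(2S)-5-methyl-2-(prop-1-en-2-yl)hex-4-enoyl]oxazolidin-2-one | C=C(C)[C@H](CC=C(C)C)C(=O)N1[C@@H](Cc2ccccc2)COC1=O | intermediate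
25 | (2S)-5-methyl-2-(prop-1-en-2-yl)hex-4-en-1-ol ((S)-lavandulol) | C=C(C)[C@H](CC=C(C)C)CO | intermediate
26 | (3S)-3-(iodomethyl)-2,6-dimethylhepta-1,5-diene ((S)-lavandulyl iodide) | C=C(C)[C@H](CC=C(C)C)CI | intermediate
27 | [(2S)-5-methyl-2-(prop-1-en-2-yl)hex-4-en-1-yl]zinc iodide | C=C(C)[C@H](CC=C(C)C)C[Zn]I | intermediate (not isolated)
28 | (2S)-7-(tert-butyldimethylsilyloxy)-2-(2,4-diacetoxyphenyl)-5-hydroxy-8-[(2R)-5-methyl-2-(prop-1-en-2-yl)hex-4-en-1-yl]chroman-4-one | C=C(C)[C@H](CC=C(C)C)Cc1c(O[Si](C)(C)C(C)(C)C)cc(O)c2c1O[C@H](c1ccc(OC(C)=O)cc1OC(C)=O)CC2=O | intermediate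
29 | (2S)-2-(2,4-diacetoxyphenyl)-5,7-dihydroxy-8-[(2R)-5-methyl-2-(prop-1-en-2-yl)hex-4-en-1-yl]chroman-4-one | C=C(C)[C@H](CC=C(C)C)Cc1c(O)cc(O)c2c1O[C@H](c1ccc(OC(C)=O)cc1OC(C)=O)CC2=O | intermediate
30 | tert-butyl 2-methylbut-3-en-2-yl carbonate | C=CC(C)(C)OC(=O)OC(C)(C)C | starting material
31 | (2S)-2-(2,4-diacetoxyphenyl)-5-hydroxy-7-[(2-methylbut-3-en-2-yl)oxy]-8-[(2R)-5-methyl-2-(prop-1-en-2-yl)hex-4-en-1-yl]chroman-4-one | C=C(C)[C@H](CC=C(C)C)Cc1c(OC(C)(C)C=C)cc(O)c2c1O[C@H](c1ccc(OC(C)=O)cc1OC(C)=O)CC2=O | intermediate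
32 | (2S)-2-(2,4-diacetoxyphenyl)-5-hydroxy-6-(3-methylbut-2-en-1-yl)-8-[(2R)-5-methyl-2-(prop-1-en-2-yl)hex-4-en-1-yl]-2,3-dihydro-6H-chromene-4,7-dione (C6 dienone, C6 unassigned) | C=C(C)[C@H](CC=C(C)C)CC1=C2O[C@H](c3ccc(OC(C)=O)cc3OC(C)=O)CC(=O)C2=C(O)C(CC=C(C)C)C1=O | intermediate (not isolated)
33 | (2S)-2-(2,4-diacetoxyphenyl)-5,7-dihydroxy-6-(3-methylbut-2-en-1-yl)-8-[(2R)-5-methyl-2-(prop-1-en-2-yl)hex-4-en-1-yl]chroman-4-one | C=C(C)[C@H](CC=C(C)C)Cc1c(O)c(CC=C(C)C)c(O)c2c1O[C@H](c1ccc(OC(C)=O)cc1OC(C)=O)CC2=O | intermediate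
34 | Kushenol B, (2S)-2-(2,4-dihydroxyphenyl)-5,7-dihydroxy-6-(3-methylbut-2-en-1-yl)-8-[(2R)-5-methyl-2-(prop-1-en-2-yl)hex-4-en-1-yl]chroman-4-one | C=C(C)[C@H](CC=C(C)C)Cc1c(O)c(CC=C(C)C)c(O)c2c1O[C@H](c1ccc(O)cc1O)CC2=O | target

**Step count**

Total: 18 steps. Longest linear sequence: 13 steps (1, 3–9, 14–18) from 2,4-dihydroxybenzaldehyde.

**Steps most likely to fail**

1. Step 14 (alkylzinc coupling at C8). Transmetalation and reductive elimination at the doubly ortho-substituted, electron-rich C8 may be slow, so that β-hydride elimination from the alkylpalladium (its β-hydrogen is allylic) and protodeiodination outrun coupling; the chelated 5-OH may also consume the zinc reagent. Fallback, from 17 and 26, back at 28: the alkyl partner is changed from zinc to a boron ate complex. Iodine–lithium exchange on 26 (t-BuLi, Et2O, −78 °C) should give (S)-lavandulyllithium F1, which is trapped with B-methoxy-9-BBN as the lithium B-lavandulyl-B-methoxy-9-borabicyclononanate F2. This borinate transfers its primary alkyl group to palladium without added base in a Suzuki–Miyaura coupling with 17 (PdCl2(dppf), THF/DMF, rt), which should give 28.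

2. Step 4 (Mitsunobu etherification). The activated carbinol may lose the oxyphosphonium group by elimination toward the cinnamate (the α-protons of the β-ester are acidic), the ortho-acetyl group may migrate to the carbinol oxygen before activation, or partial SN1 substitution may erode the configuration. Fallback, from 2, back at 11: the acidifying ester is removed from the Mitsunobu substrate. Catalytic asymmetric allylation of 2 (allyltributylstannane, SiCl4, the same chiral bisphosphoramide, −78 °C, Re-face addition) should give 4-[(1R)-1-hydroxybut-3-en-1-yl]-1,3-phenylene diacetate F3. Mitsunobu reaction with 8 then gives the (S)-ether 4-[(1S)-1-[3,5-bis(benzyloxy)phenoxy]but-3-en-1-yl]-1,3-phenylene diacetate F4, whose β-hydrogens are not activated. Dihydroxylation (OsO4 cat., NMO) gives the diol F5, periodate cleavage gives the β-aryloxy aldehyde F6, and Pinnick oxidation (NaClO2, NaH2PO4, 2-methylbut-2-ene) returns the acid 11.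

3. Step 6 (key ring closure). The benzylic C2–O1 bond may ionise under the acidic acylation conditions, with loss of configuration or of the aryloxy group, or the triether ring may be trifluoroacetylated intermolecularly before it cyclises. Fallback, from 2, back at 13: the pyranone ring is closed at O1–C2 instead, with the ketone already on the A ring. 1-[2,4-Bis(benzyloxy)-6-hydroxyphenyl]ethan-1-one F7 is converted (TMSOTf, Et3N) into its bis(trimethylsilyl) derivative F8, the enol ether of which adds to 2 in the same catalytic Mukaiyama aldol to give, after work-up, the (R)-β-hydroxy ketone F9. Intramolecular Mitsunobu reaction (PPh3, DIAD) then displaces the carbinol oxygen by the ortho-phenol with inversion and should give 13.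

**Further compounds**

F1 | step 14 | (S)-lavandulyllithium, [(2S)-5-methyl-2-(prop-1-en-2-yl)hex-4-en-1-yl]lithium | C=C(C)[C@H](CC=C(C)C)C[Li]
F2 | step 14 | lithium B-[(2S)-5-methyl-2-(prop-1-en-2-yl)hex-4-en-1-yl]-B-methoxy-9-borabicyclo[3.3.1]nonanate | C=C(C)[C@H](CC=C(C)C)C[B-]1(OC)C2CCCC1CCC2.[Li+]
F3 | step 4 | 4-[(1R)-1-hydroxybut-3-en-1-yl]-1,3-phenylene diacetate | O[C@@H](c1ccc(OC(C)=O)cc1OC(C)=O)CC=C
F4 | step 4 | 4-[(1S)-1-[3,5-bis(benzyloxy)phenoxy]but-3-en-1-yl]-1,3-phenylene diacetate | c1c(OCc2ccccc2)cc(OCc2ccccc2)cc1O[C@H](c1ccc(OC(C)=O)cc1OC(C)=O)CC=C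
F5 | step 4 | 4-[(1S)-1-[3,5-bis(benzyloxy)phenoxy]-3,4-dihydroxybutyl]-1,3-phenylene diacetate (C3 epimers) | c1c(OCc2ccccc2)cc(OCc2ccccc2)cc1O[C@H](c1ccc(OC(C)=O)cc1OC(C)=O)CC(O)CO
F6 | step 4 | 4-[(1S)-1-[3,5-bis(benzyloxy)phenoxy]-3-oxopropyl]-1,3-phenylene diacetate | c1c(OCc2ccccc2)cc(OCc2ccccc2)cc1O[C@H](c1ccc(OC(C)=O)cc1OC(C)=O)CC=O
F7 | step 6 | 1-[2,4-bis(benzyloxy)-6-hydroxyphenyl]ethan-1-one | CC(=O)c1c(O)cc(OCc2ccccc2)cc1OCc1ccccc1
F8 | step 6 | [1-[2,4-bis(benzyloxy)-6-(trimethylsilyloxy)phenyl]ethenyloxy]trimethylsilane | C=C(O[Si](C)(C)C)c1c(O[Si](C)(C)C)cc(OCc2ccccc2)cc1OCc1ccccc1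
F9 | step 6 | 4-[(1R)-3-[2,4-bis(benzyloxy)-6-hydroxyphenyl]-1-hydroxy-3-oxopropyl]-1,3-phenylene diacetate | O[C@@H](c1ccc(OC(C)=O)cc1OC(C)=O)CC(=O)c1c(O)cc(OCc2ccccc2)cc1OCc1ccccc1
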